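**Plan**

- Retrosynthesis: the three aryl O–CH3 bonds are cut first, then a carboxyl group is placed on ring A at C2, the carbon between C1–OH and the chain-bearing C3. The resulting salicylate ring is opened at C5–C6 and C2–C3 into two three-carbon pieces.
- Enabling feature: ring A is a meta-alkylphenol, so its C2 can carry CO2Me. As a 6-alkylsalicylate its carbons C2, C1 and C6 map onto C2–C4 of acetoacetate, and C3, C4 and C5 onto the O=C–CH2–CH(OMe)2 unit of a beta-keto acetal.
- The keto acetal is traced through an ynone and a Weinreb amide to a methyl ester. The C–D ethylene bridge is cut at a former C=C (Wittig, then H2) and the B–O–C ether at the O–C(ring C) bond (CuI-catalysed O-arylation).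
- Forward: rings B, C and D are bought as arenes and joined, ether first and bridge second. The side chain is grown to the keto acetal, and ring A, the only ring built, closes in the [3+3] step. Saponification, decarboxylation and O-demethylation finish the route.
- Stereochemistry: the target has no stereocentre. The E/Z mixture of the Wittig alkene and the transient sp3 centres of the ring A precursor are erased.

Key step: step 10

Remark: ring A = 3-hydroxyphenyl, ring B = the para-phenylene, ring C = the ring bearing OH and the aryloxy group, ring D = the hydroquinone ring. In the names below, Ar = 4-[5-[2-(2,5-dimethoxyphenyl)ethyl]-2-methoxyphenoxy]phenyl (rings B, C and D with three methyl ethers). Compound 1 and all unnumbered reagents are taken as commercial.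

**Route**

Step 1
Reactants: 1 methyl 3-(4-hydroxyphenyl)propanoate; 2 3-bromo-4-methoxybenzaldehyde
Product: 3 methyl 3-[4-(5-formyl-2-methoxyphenoxy)phenyl]propanoate
Conditions: CuI (10 mol%), picolinic acid (20 mol%), K3PO4, DMSO, 90 °C
Reagents that add atoms: none
Why: Ullmann-type diaryl ether synthesis; CuI with picolinic acid couples phenoxides with ortho-substituted aryl bromides under a mild phosphate base that should leave the aldehyde and the methyl ester untouched.

Step 2
Reactants: 4 2,5-dimethoxybenzyl alcohol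
Product: 5 (2,5-dimethoxybenzyl)triphenylphosphonium bromide
Conditions: PPh3·HBr, MeCN, reflux
Reagents that add atoms: triphenylphosphine hydrobromide, Br.c1ccc(cc1)P(c1ccccc1)c1ccccc1
Why: The electron-rich benzylic alcohol is ionised by HBr and captured by PPh3 (SN1-type phosphonium salt formation), which gives the Wittig salt in one operation.

Step 3
Reactants: 3 methyl 3-[4-(5-formyl-2-methoxyphenoxy)phenyl]propanoate; 5 (2,5-dimethoxybenzyl)triphenylphosphonium bromide
Product: 7 methyl 3-[4-[5-[2-(2,5-dimethoxyphenyl)ethenyl]-2-methoxyphenoxy]phenyl]propanoate (E/Z mixture), via (2,5-dimethoxybenzylidene)triphenylphosphorane 6 (not isolated)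
Conditions: K2CO3, 18-crown-6 (cat.), CH2Cl2, reflux
Reagents that add atoms: none
Why: Wittig olefination of the aryl aldehyde with the semi-stabilised benzylic ylide under solid–liquid phase-transfer conditions is mild enough to spare the methyl ester, and the alkene geometry is irrelevant because the double bond is reduced next.

Step 4
Reactants: 7 methyl 3-[4-[5-[2-(2,5-dimethoxyphenyl)ethenyl]-2-methoxyphenoxy]phenyl]propanoate (E/Z mixture)
Product: 8 methyl 3-Ar-propanoate
Conditions: H2 (1 atm), Pd/C, EtOAc, rt
Reagents that add atoms: none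
Why: Heterogeneous catalytic hydrogenation of a stilbene is fast and should not touch the diaryl ether, the aryl methyl ethers or the ester.

Step 5
Reactants: 8 methyl 3-Ar-propanoate
Product: 9 N-methoxy-N-methyl-3-Ar-propanamide
Conditions: MeNHOMe·HCl, iPrMgCl, THF, −20 to 0 °C
Reagents that add atoms: N,O-dimethylhydroxylamine hydrochloride, CNOC.Cl
Why: Direct aminolysis of the methyl ester by the chloromagnesium amide of N,O-dimethylhydroxylamine made in the flask (Weinreb amide synthesis), the magnesium-bound product resisting further attack.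

Step 6
Reactants: 9 N-methoxy-N-methyl-3-Ar-propanamide
Product: 11 5-Ar-pent-1-yn-3-one, via bromomagnesium hemiaminal chelate 10 (not isolated)
Conditions: HC≡CMgBr, THF, 0 °C; inverse quench into cold 1 M HCl
Reagents that add atoms: ethynylmagnesium bromide, C#C[Mg]Br
Why: Weinreb ketone synthesis; the alkynyl Grignard reagent adds once to give the stable chelate 10, which collapses to the ynone only on acidic quench, the acid also keeping the liberated amine protonated so that it cannot add to the ynone.

Step 7
Reactants: 11 5-Ar-pent-1-yn-3-one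
Product: 13 1,1-dimethoxy-5-Ar-pentan-3-one, via (E)-1-methoxy-5-Ar-pent-1-en-3-one 12 (not isolated)
Conditions: NaOMe (cat.), MeOH, 0 °C to rt; AcOH quench before concentration
Reagents that add atoms: methanol, CO
Why: Base-catalysed double oxa-Michael addition of methanol to a terminal ynone; the first addition gives the beta-methoxy enone 12 and the second the dimethyl acetal, which is favoured in neat methanol.

Step 8
Reactants: 14 methyl acetoacetate
Product: 15 methyl 3-(trimethylsilyloxy)but-2-enoate (E/Z mixture)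
Conditions: TMSCl, Et3N, hexane, rt
Reagents that add atoms: chlorotrimethylsilane, C[Si](C)(C)Cl
Why: O-silylation of the enol of a beta-keto ester with TMSCl and Et3N (silyl enol ether formation).

Step 9
Reactants: 15 methyl 3-(trimethylsilyloxy)but-2-enoate
Product: 17 (1Z)-1-methoxy-1,3-bis(trimethylsilyloxy)buta-1,3-diene (geometry as formed; not critical), via lithium dienolate 16 (not isolated)
Conditions: LiN(iPr)2, THF, −78 °C; then TMSCl, −78 °C to rt
Reagents that add atoms: chlorotrimethylsilane, C[Si](C)(C)Cl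
Why: Kinetic gamma-deprotonation of the silyloxy crotonate gives the extended dienolate 16, whose O-silylation furnishes the 1,3-bis(silyloxy)diene (the standard preparation of this diene).

Step 10
Reactants: 13 1,1-dimethoxy-5-Ar-pentan-3-one; 17 (1Z)-1-methoxy-1,3-bis(trimethylsilyloxy)buta-1,3-diene
Product: 20 methyl 2-hydroxy-6-(2-Ar-ethyl)benzoate, via open-chain keto ester 18 (not isolated), via cyclic aldol 19 (not isolated)
Conditions: TiCl4 (2 equiv), CH2Cl2, −78 °C to rt; then H2O
Reagents that add atoms: none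
Why: TiCl4 ionises the dimethyl acetal of 13 to an oxocarbenium ion, which the terminal CH2 of diene 17 attacks in a vinylogous Mukaiyama aldol reaction to give the open-chain adduct 18 as its titanium or silyl enolate. The remaining enol carbon (C2 of the acetoacetate unit) then adds to the titanium-activated ketone in an intramolecular aldol reaction, a 6-(enolendo)-exo-trig closure that forms ring A as cyclohexanone 19; loss of water and methanol aromatises it. The closest known reaction type is the TiCl4-mediated [3+3] cycloaromatisation of 1,3-bis(silyloxy)dienes with beta-keto acetals to salicylates. No stereocentre is created in the product, the three sp3 centres of 19 being erased on aromatisation. The selectivity needed is regiochemical, since the chain must end beside the ester carbon: the acetal-derived oxocarbenium ion is far more electrophilic than the ketone and meets the most nucleophilic diene terminus first, which leaves the ketone carbon to bond to the central carbon. The aryl methyl ethers and the diaryl ether should be inert to TiCl4 at low temperature.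

Step 11
Reactants: 20 methyl 2-hydroxy-6-(2-Ar-ethyl)benzoate
Product: 21 2-hydroxy-6-(2-Ar-ethyl)benzoic acid
Conditions: KOH, DMSO/H2O, 90 °C; then aq. HCl
Reagents that add atoms: potassium hydroxide, [K+].[OH-]
Why: Saponification of the hindered, hydrogen-bonded methyl salicylate needs forcing aqueous KOH in DMSO, and no other group in the molecule is base-labile.

Step 12
Reactants: 21 2-hydroxy-6-(2-Ar-ethyl)benzoic acid
Product: 22 3-(2-Ar-ethyl)phenol
Conditions: quinoline, 200 °C, N2
Reagents that add atoms: none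
Why: Thermal protodecarboxylation of a 6-alkylsalicylic acid by ipso-protonation through the keto tautomer, as in the conversion of anacardic acids into cardanols and of lunularic acid into lunularin.

Step 13
Reactants: 22 3-(2-Ar-ethyl)phenol
Product: 23 2-[2-[4-hydroxy-3-[4-[2-(3-hydroxyphenyl)ethyl]phenoxy]phenyl]ethyl]benzene-1,4-diol (CNP0300581.0)
Conditions: BBr3 (6 equiv), CH2Cl2, −78 °C to rt; then degassed H2O, work-up under N2
Reagents that add atoms: none
Why: BBr3 cleaves the three aryl methyl ethers by Lewis acid complexation and SN2 attack of bromide on methyl, leaving the diaryl ether and both bibenzyl bridges intact, the borate esters being hydrolysed on work-up.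

**Compound list**

1 | methyl 3-(4-hydroxyphenyl)propanoate | COC(=O)CCc1ccc(O)cc1 | starting material
2 | 3-bromo-4-methoxybenzaldehyde | COc1ccc(C=O)cc1Br | starting material
3 | methyl 3-[4-(5-formyl-2-methoxyphenoxy)phenyl]propanoate | COC(=O)CCc1ccc(Oc2cc(C=O)ccc2OC)cc1 | intermediate
4 | 2,5-dimethoxybenzyl alcohol | COc1ccc(OC)c(CO)c1 | starting material
5 | (2,5-dimethoxybenzyl)triphenylphosphonium bromide | COc1ccc(OC)c(C[P+](c2ccccc2)(c2ccccc2)c2ccccc2)c1.[Br-] | intermediate
6 | (2,5-dimethoxybenzylidene)triphenylphosphorane (ylide, not isolated) | COc1ccc(OC)c(C=P(c2ccccc2)(c2ccccc2)c2ccccc2)c1 | intermediate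
7 | methyl 3-[4-[5-[2-(2,5-dimethoxyphenyl)ethenyl]-2-methoxyphenoxy]phenyl]propanoate (E/Z mixture, geometry undefined) | COC(=O)CCc1ccc(Oc2cc(C=Cc3cc(OC)ccc3OC)ccc2OC)cc1 | intermediate
8 | methyl 3-[4-[5-[2-(2,5-dimethoxyphenyl)ethyl]-2-methoxyphenoxy]phenyl]propanoate | COC(=O)CCc1ccc(Oc2cc(CCc3cc(OC)ccc3OC)ccc2OC)cc1 | intermediate
9 | 3-[4-[5-[2-(2,5-dimethoxyphenyl)ethyl]-2-methoxyphenoxy]phenyl]-N-methoxy-N-methylpropanamide | CON(C)C(=O)CCc1ccc(Oc2cc(CCc3cc(OC)ccc3OC)ccc2OC)cc1 | intermediate
10 | bromomagnesium hemiaminal chelate from 9 and the alkynyl Grignard reagent (not isolated) | CON(C)C(O[Mg]Br)(C#C)CCc1ccc(Oc2cc(CCc3cc(OC)ccc3OC)ccc2OC)cc1 | intermediate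
11 | 5-[4-[5-[2-(2,5-dimethoxyphenyl)ethyl]-2-methoxyphenoxy]phenyl]pent-1-yn-3-one | C#CC(=O)CCc1ccc(Oc2cc(CCc3cc(OC)ccc3OC)ccc2OC)cc1 | intermediate
12 | (E)-5-[4-[5-[2-(2,5-dimethoxyphenyl)ethyl]-2-methoxyphenoxy]phenyl]-1-methoxypent-1-en-3-one (not isolated; geometry immaterial) | CO/C=C/C(=O)CCc1ccc(Oc2cc(CCc3cc(OC)ccc3OC)ccc2OC)cc1 | intermediate
13 | 5-[4-[5-[2-(2,5-dimethoxyphenyl)ethyl]-2-methoxyphenoxy]phenyl]-1,1-dimethoxypentan-3-one | COC(OC)CC(=O)CCc1ccc(Oc2cc(CCc3cc(OC)ccc3OC)ccc2OC)cc1 | intermediate
14 | methyl acetoacetate | COC(=O)CC(C)=O | starting material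
15 | methyl 3-(trimethylsilyloxy)but-2-enoate (E/Z mixture, geometry undefined) | COC(=O)C=C(C)O[Si](C)(C)C | intermediate
16 | lithium dienolate of 15, lithium 1-methoxy-3-(trimethylsilyloxy)buta-1,3-dien-1-olate (not isolated) | C=C(O[Si](C)(C)C)C=C(OC)O[Li] | intermediate
17 | (1Z)-1-methoxy-1,3-bis(trimethylsilyloxy)buta-1,3-diene | CO/C(O[Si](C)(C)C)=C/C(=C)O[Si](C)(C)C | intermediate
18 | methyl 9-[4-[5-[2-(2,5-dimethoxyphenyl)ethyl]-2-methoxyphenoxy]phenyl]-5-methoxy-3,7-dioxononanoate (present as its titanium or silyl enolate; not isolated; racemic) | COC(=O)CC(=O)CC(OC)CC(=O)CCc1ccc(Oc2cc(CCc3cc(OC)ccc3OC)ccc2OC)cc1 | intermediate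
19 | methyl 2-[2-[4-[5-[2-(2,5-dimethoxyphenyl)ethyl]-2-methoxyphenoxy]phenyl]ethyl]-2-hydroxy-4-methoxy-6-oxocyclohexane-1-carboxylate (diastereomer mixture; not isolated) | COC(=O)C1C(=O)CC(OC)CC1(O)CCc1ccc(Oc2cc(CCc3cc(OC)ccc3OC)ccc2OC)cc1 | intermediate
20 | methyl 2-[2-[4-[5-[2-(2,5-dimethoxyphenyl)ethyl]-2-methoxyphenoxy]phenyl]ethyl]-6-hydroxybenzoate | COC(=O)c1c(O)cccc1CCc1ccc(Oc2cc(CCc3cc(OC)ccc3OC)ccc2OC)cc1 | intermediate
21 | 2-[2-[4-[5-[2-(2,5-dimethoxyphenyl)ethyl]-2-methoxyphenoxy]phenyl]ethyl]-6-hydroxybenzoic acid | OC(=O)c1c(O)cccc1CCc1ccc(Oc2cc(CCc3cc(OC)ccc3OC)ccc2OC)cc1 | intermediate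
22 | 3-[2-[4-[5-[2-(2,5-dimethoxyphenyl)ethyl]-2-methoxyphenoxy]phenyl]ethyl]phenol | Oc1cccc(CCc2ccc(Oc3cc(CCc4cc(OC)ccc4OC)ccc3OC)cc2)c1 | intermediate
23 | 2-[2-[4-hydroxy-3-[4-[2-(3-hydroxyphenyl)ethyl]phenoxy]phenyl]ethyl]benzene-1,4-diol | Oc1cccc(CCc2ccc(Oc3cc(CCc4cc(O)ccc4O)ccc3O)cc2)c1 | target

**Step count and risks**

Total steps: 13. Longest linear sequence: 10 steps (steps 1, 3, 4, 5, 6, 7, 10, 11, 12, 13).

Steps most likely to fail:

Step 10. The keto acetal may lose methanol to the beta-methoxy enone before the C–C bond forms, and the diene may be protodesilylated, so that the cyclisation stalls at the open-chain stage or regiocontrol is eroded. The fallback sets out from ynone 11 and builds ring A by a Michael addition–aldol condensation cascade with dimethyl 3-oxopentanedioate (NaOMe, MeOH/THF, rt to 60 °C). The C2 carbanion of the diester adds to the alkyne terminus, the C4 carbon then condenses with the ketone, and dehydration should give dimethyl 2-hydroxy-4-(2-Ar-ethyl)benzene-1,3-dicarboxylate F1. Saponification (KOH, DMSO/H2O, 100 °C, then aq. HCl) gives 2-hydroxy-4-(2-Ar-ethyl)benzene-1,3-dicarboxylic acid F2. Both of its carboxyl groups are ortho to the phenol and should be lost on heating in quinoline at 200 °C, which returns to the route at 22.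

Step 1. Oxidative addition into the electron-rich, ortho-methoxy-substituted C–Br bond may be slow, letting base-mediated degradation of the aldehyde or hydrolysis of the ester compete. The fallback forms the ether by nucleophilic aromatic substitution instead and sets out from phosphonium salt 5. Wittig reaction of 5 with isovanillin (3-hydroxy-4-methoxybenzaldehyde; KOtBu, 2.2 equiv, THF) gives 5-[2-(2,5-dimethoxyphenyl)ethenyl]-2-methoxyphenol F3 as an E/Z mixture. SNAr of its phenoxide on 4-fluorobenzaldehyde (K2CO3, DMF, 130 °C) gives 4-[5-[2-(2,5-dimethoxyphenyl)ethenyl]-2-methoxyphenoxy]benzaldehyde F4. Horner–Wadsworth–Emmons olefination with trimethyl phosphonoacetate (NaH, THF) gives methyl (E)-3-[4-[5-[2-(2,5-dimethoxyphenyl)ethenyl]-2-methoxyphenoxy]phenyl]prop-2-enoate F5, and hydrogenation of both alkenes (H2, Pd/C, EtOAc) returns to the route at 8.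

Step 6. The liberated N,O-dimethylhydroxylamine may add to the ynone in a conjugate sense during the quench, and the terminal ynone may oligomerise under basic conditions. The fallback sets out from Weinreb amide 9 and avoids the ynone altogether. MeMgBr (THF, 0 °C) gives the methyl ketone 4-Ar-butan-2-one F6. Kinetic enolisation at the methyl group (LiN(iPr)2, THF, −78 °C, then TMSCl) gives the silyl enol ether trimethyl[(4-Ar-but-1-en-2-yl)oxy]silane F7. Mukaiyama-type addition of F7 to trimethyl orthoformate (TMSOTf cat., CH2Cl2, −78 °C) should give the keto acetal and returns to the route at 13.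

**Further compounds**

F1 | step 10 | dimethyl 4-[2-[4-[5-[2-(2,5-dimethoxyphenyl)ethyl]-2-methoxyphenoxy]phenyl]ethyl]-2-hydroxybenzene-1,3-dicarboxylate | COC(=O)c1ccc(CCc2ccc(Oc3cc(CCc4cc(OC)ccc4OC)ccc3OC)cc2)c(C(=O)OC)c1O
F2 | step 10 | 4-[2-[4-[5-[2-(2,5-dimethoxyphenyl)ethyl]-2-methoxyphenoxy]phenyl]ethyl]-2-hydroxybenzene-1,3-dicarboxylic acid | OC(=O)c1ccc(CCc2ccc(Oc3cc(CCc4cc(OC)ccc4OC)ccc3OC)cc2)c(C(O)=O)c1O
F3 | step 1 | 5-[2-(2,5-dimethoxyphenyl)ethenyl]-2-methoxyphenol (E/Z mixture) | COc1ccc(OC)c(C=Cc2ccc(OC)c(O)c2)c1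
F4 | step 1 | 4-[5-[2-(2,5-dimethoxyphenyl)ethenyl]-2-methoxyphenoxy]benzaldehyde (E/Z mixture) | COc1ccc(OC)c(C=Cc2ccc(OC)c(Oc3ccc(C=O)cc3)c2)c1
F5 | step 1 | methyl (E)-3-[4-[5-[2-(2,5-dimethoxyphenyl)ethenyl]-2-methoxyphenoxy]phenyl]prop-2-enoate (stilbene alkene E/Z) | COC(=O)/C=C/c1ccc(Oc2cc(C=Cc3cc(OC)ccc3OC)ccc2OC)cc1
F6 | step 6 | 4-[4-[5-[2-(2,5-dimethoxyphenyl)ethyl]-2-methoxyphenoxy]phenyl]butan-2-one | CC(=O)CCc1ccc(Oc2cc(CCc3cc(OC)ccc3OC)ccc2OC)cc1
F7 | step 6 | [4-[4-[5-[2-(2,5-dimethoxyphenyl)ethyl]-2-methoxyphenoxy]phenyl]but-1-en-2-yl]oxy-trimethylsilane | C=C(O[Si](C)(C)C)CCc1ccc(Oc2cc(CCc3cc(OC)ccc3OC)ccc2OC)cc1
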